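**Atom numbering.** Ring A is C1–C5 and C10, ring B is C5–C10, ring C is C8, C9, C11–C14. C15 is the benzylic CH2 on C14, C16 and C17 are the methyls on C13 and C8, C18 is the methyl on C4, C19 the lactone carbonyl on C4, C20 the lactone OCH2 on C10. β is the face that carries C17.

**Compound numbers used throughout.** 1 (+)-podocarpic acid; 2 methyl podocarpate; 3 seco-diacid; 4 C8 methyl ester C9 acid; 5 C20 acetate; 6 C20 alcohol; 7 lactone acid; 8 lactone acid chloride; 9 lactone aldehyde; 10 diethyl (phenylsulfonylmethyl)phosphonate; 11 vinyl sulfone ester; 12 vinyl sulfone acid; 13 Meldrum's acid; 14 ethanethiol; 15 acyl Meldrum's acid; 16 β-keto thioester; 17 2,5-dimethoxybenzyl bromide; 18 benzylated β-keto thioester; 19 (Z)-enol triflate; 20 (E)-enethioate; 21 (E)-enone; 22 silyloxydiene (cycloaddition precursor); 23 cycloadduct; 24 desulfonylated enol ether; 25 tricyclic 13-ketone; 26 exocyclic alkene; 27 di-O-methyl ether of the target; 28 quinone; 29 strongylophorine-8.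

## Analysis of the target

Strongylophorine-8 (29) is an all-trans perhydrophenanthrene (rings A, B and C) in which the C4 carboxyl carbon C19 and the C10 hydroxymethyl carbon C20 are joined as a δ-lactone that bridges ring A 1,3-diaxially, and C14 carries a 2,5-dihydroxybenzyl group through C15. It has seven stereocentres: C4, C5 and C10 in ring A, C8 and C9 at the B/C fusion, and C13 and C14 in ring C; C4, C8 and C10 are quaternary and C13 is a tertiary carbinol. C8, C9 and C10 are contiguous, and C20, C17 and C16 all stand axial on the β face, each 1,3-diaxial to the next, whereas the 13-hydroxyl and the 14-arylmethyl group are equatorial. The sensitive groups are the hydroquinone (air oxidation), the tertiary alcohol next to an electron-rich arene (acid-induced dehydration or chroman formation) and the lactone (carbon nucleophiles and strong hydride donors). Three things make the synthesis hard: the crowded C8–C9–C10 array, the oxidation level of the unactivated C20, and the axial methyl and equatorial hydroxyl at C13, which is the opposite of what methyl addition to a 13-ketone would deliver. The strategy rests on one feature: rings B and C share the C8–C9 bond, and ring C carries oxygen at C13. Ring C therefore maps onto the [4+2] adduct of a 2-oxygenated diene C8=C14–C13=C12 and a C9=C11 dienophile, and the four atoms C7, C6, C5 and C10 that link the two are exactly the remainder of ring B.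

## Retrosynthetic reasoning

**29 to 27.** The two aryl O–H bonds are traced back to methyl ethers. The hydroquinone is the most fragile part of 29 and is unmasked last, through quinone 28, under conditions that touch neither the lactone nor the tertiary alcohol. This lets the arene travel through the whole route as the robust dimethoxybenzyl group of 17.

**27 to 26 to 25.** The C13–O bond is cut to the exocyclic alkene 26, and the C13=C16 bond of 26 to ketone 25. Cutting C13–C16 directly (methyl addition to 25) is rejected: the axial β face of C13 is shielded by the syn-axial C17, so a methyl nucleophile would enter equatorially and place the hydroxyl axial. Putting the carbon on first and delivering oxygen to a C13 radical from the open equatorial side gives the required axial methyl and equatorial hydroxyl.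

**25 to 23.** The C11–S bond and the O–Si bond are cut. The forward order matters: the sulfone must be cleaved while C13 is still a silyl enol ether (24), because once the enol ether is hydrolysed the sulfonyl group sits β to a carbonyl and would be lost by elimination. Hydrolysis then sets C14 by protonation from the α face, which is also the thermodynamically preferred outcome.

**23 to 22 (key disconnection).** The bonds C8–C9 and C11–C12 are cut. This opens rings B and C together and removes C8, C9 and the transient C11 centre, leaving 22, a ring A lactone with two arms: a vinyl sulfone on C10 and a silyloxydiene chain on C5. No other pair of bonds takes the target apart into a single ring that carries only the chiral-pool stereocentres C4, C5 and C10. The forward reaction has to form a bond between a fully substituted diene terminus and a neopentyl alkene carbon, with trans B/C fusion.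

**22 to 21 to 19 to 18 to 16.** The diene is the kinetic silyl enol ether of the methyl enone 21. The tetrasubstituted C8=C14 alkene of 21 needs the C17 methyl cis to C13. It is traced to the (Z)-enol triflate 19 by cutting C8–C17 and C13–C12, both bonds being made by methyl transfer. 19 comes from the β-keto thioester 18, whose chelated enolate fixes the geometry. A thioester is chosen over an ester because its acyl–sulfur bond can be exchanged for a methyl group by a catalytic methyl transfer that spares the lactone and the vinyl sulfone. 18 comes from 16 by cutting C14–C15, an alkylation with 17.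

**16 to 12.** The C8–C14 bond is cut: a two-carbon homologation of the side-chain acid 12 with 13, the thiol 14 providing the thioester.

**12 to 11 to 9.** The C9=C11 bond is cut to the non-enolisable aldehyde 9 and the phosphonate 10, which supplies C11 and the sulfonyl group. The C8 ester of 11 is a protecting group that is removed to give 12.

**9 to 7 to 5 to 4.** The aldehyde is the reduced form of the C9 acid 7. The C20–O bond of the lactone is traced to a C20–H bond in 4. In 4 the free C9 carboxyl sits geminal to the C20 methyl on C10, the ideal arrangement for carboxylate-directed β-C–H oxygenation. Once C20 carries oxygen (5, 6), only it, and not C9, is cis to the C19 ester, so lactonisation is unambiguous.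

**4 to 3 to 2 to 1.** The carboxyl carbons C8 and C9 of 3 are the two ring-fusion carbons of the aromatic ring of 2. Oxidative degradation of that ring removes C11–C14 and leaves C8 and C9 as acids, exactly the two carbons at which the key step later forms bonds. C4, C5 and C10 come unchanged from (+)-podocarpic acid 1, and the hindered C19 acid is protected as its methyl ester before the degradation.

## Alternatives that were turned down

**Alternative 1:** The disconnection is the C8–C17 bond, made by way of a cyclopropane. In the forward direction a hydroxyl-directed Simmons–Smith cyclopropanation of the tricyclic allylic alcohol A1 (8(14)-ene, 13β-hydroxyl) would deliver CH2 to the β face and give the 8β,14β-methano alcohol A2. After oxidation at C13, reductive opening of the three-membered ring would leave the C8 methyl, and the C14 enolate so formed could even be intercepted by 17. In its favour: directed cyclopropanation is highly predictable in rate and facial sense, and on that point it is stronger than a hindered cycloaddition. Against it: the step creates one skeletal bond and no ring. It presupposes A1, the complete tricyclic lactone with an 8(14)-alkene and no C8 substituent. A1 would have to be built by other means, and C20 would have to be oxidised on an intact tricycle, where the C9 carboxyl handle used here does not exist. The β-face delivery is also syn to the C20 bridge. The chosen route is less certain at its key step, but it builds two rings, two skeletal bonds and the C8 and C9 stereocentres at once, starting from 9, which is only six steps removed from 1.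

**Alternative 2:** The disconnection is the C9–C10 bond, with C20 functionalised in the same event. The alkenyl triflate A3, whose ring C is tethered through C7 and C6 to a ring A ester with an exocyclic C10 methylene, would add oxidatively to zerovalent palladium and undergo 6-exo carbopalladation. The neopentyl alkylpalladium, which has no β-hydrogen, would be captured by a diboron reagent to give the C20 boronate A4. In its favour: it is convergent, it forms the C10 quaternary centre, and it installs the C20 heteroatom handle without any C–H oxidation; on C20 it is stronger than the chosen route. Against it: the ring C half of A3 must arrive enantiopure with C8 (quaternary), C13 and C14 already set, which is a long fragment synthesis. The facial course of the carbopalladation at C10 depends on tether conformation next to the C4 quaternary centre. A4 is left with a C9=C11 alkene flanked by two quaternary carbons that must be reduced with H9 α, and the lactone has still to be closed. The chosen strategy takes C4, C5 and C10 from the chiral pool and sets C8 and C9 in the ring-forming step itself.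

**Alternative 3:** The disconnection is the arene: three C–C bonds of the hydroquinone ring. On warming, the terminal alkyne of the propargyl terpenoid A5 would insert into the chromium carbene A6, (CO)5Cr=C(OMe)CH=CH2, a carbonyl ligand would follow, and electrocyclisation of the resulting vinylketene would close the arene as the 4-methoxyphenol A7 (Dötz benzannulation). In its favour: the electron-rich ring appears only at the end, its regiochemistry (alkyne substituent next to the phenol) is dependable, and the two oxygens emerge differentiated, which is useful for congeners. Against it: it leaves every real difficulty of the target untouched (rings B and C, C8 and C9, the lactone, C13). It needs stoichiometric chromium in the labile complex A6, and the propargyl group of A5 must first be attached at the hindered C14. A7 is still a methyl ether that needs an oxidative demethylation, so nothing is saved against carrying the dimethoxybenzyl group of 17. It is an endgame tactic that could be grafted onto another skeleton synthesis, whereas the chosen strategy solves the skeleton.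

Key step: step 14

Remark: 18 is formed as a mixture of C14 epimers; both give the same enolate in step 11, so the mixture is carried on.

## Route

Step 1
Reactants: 1 (+)-podocarpic acid
Product: 2 methyl podocarpate (C19 methyl ester, free 12-phenol)
Conditions: MeI, KHCO3, DMF, rt
Reagents that add atoms: iodomethane, CI
Why: Carboxylate alkylation (SN2 on iodomethane) esterifies the hindered axial C19 acid, which resists Fischer conditions; hydrogencarbonate does not ionise the phenol, so only the acid is methylated.

Step 2
Reactants: 2 methyl podocarpate
Product: 3 seco-diacid (ring A with C4 α-CH3 and β-CO2Me, C5 α-H carrying CH2CH2CO2H = C6–C8, C10 β-CH3 = C20 and CO2H = C9)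
Conditions: RuCl3 hydrate (5 mol %), NaIO4, EtOAc/MeCN/H2O, rt
Reagents that add atoms: sodium periodate, [Na+].[O-]I(=O)(=O)=O; water, O
Why: RuO4 generated in situ degrades the electron-rich phenol ring (oxidative arene degradation); the four CH/C–OH carbons C11–C14 are lost and the two ring-fusion carbons remain as carboxyl groups, C8 on C7 and C9 on C10. C4, C5 and C10 are not touched.

Step 3
Reactants: 3 seco-diacid
Product: 4 C8 methyl ester C9 acid
Conditions: AcCl (cat.), MeOH, rt
Reagents that add atoms: methanol, CO
Why: Fischer esterification discriminates by hindrance: the chain acid C8 reacts, whereas the C9 acid on the quaternary C10 does not.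

Step 4
Reactants: 4 C8 methyl ester C9 acid
Product: 5 C20 acetate (C10 carries CH2OAc and CO2H)
Conditions: Pd(OAc)2 (10 mol %), N-acetyl-β-alanine (20 mol %), PhI(OAc)2, Ac2O, (CF3)2CHOH, 80 °C
Reagents that add atoms: (diacetoxyiodo)benzene, CC(=O)OI(OC(C)=O)c1ccccc1
Why: Carboxylate-directed β-C(sp3)–H acetoxylation: divalent palladium bound to the C9 carboxylate activates the geminal C20 methyl through a five-membered palladacycle, the iodine reagent oxidises it to tetravalent palladium, and C–O reductive elimination gives the acetate. The reaction type is established for α-quaternary acids such as 1-methylcyclohexanecarboxylic acid; the methyl C–H is preferred over ring CH2, and the C9 acid is the only free acid.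

Step 5
Reactants: 5 C20 acetate
Product: 7 lactone acid (C19–O–C20 δ-lactone, C9 acid, C8 methyl ester), via C20 alcohol 6 (not isolated)
Conditions: AcCl (cat.), MeOH, 50 °C; then TsOH·H2O (cat.), PhMe, 80 °C
Reagents that add atoms: none
Why: Acid-catalysed methanolysis frees the C20 hydroxyl, which is cis and 1,3-diaxial to the C19 ester and closes the six-membered lactone by acyl substitution; closure onto C9 would be a β-lactone and onto C8 a seven-membered ring, so neither competes. The hindered C9 acid is not esterified and the C8 ester stays a methyl ester in methanol.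

Step 6
Reactants: 7 lactone acid
Product: 9 lactone aldehyde (C9 = CHO), via acid chloride 8 (not isolated)
Conditions: (COCl)2, DMF (cat.), CH2Cl2, 0 °C to rt; then LiAlH(OtBu)3, THF, −78 °C
Reagents that add atoms: none
Why: Acid chloride formation followed by partial reduction with the bulky alkoxyaluminium hydride, which at low temperature reduces acyl chlorides but not the lactone or the methyl ester; the neopentyl aldehyde is not reduced further.

Step 7
Reactants: 9 lactone aldehyde; 10 diethyl (phenylsulfonylmethyl)phosphonate
Product: 11 vinyl sulfone ester ((E)-C9=C11–SO2Ph on C10)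
Conditions: NaH, THF, 0 °C to rt
Reagents that add atoms: none
Why: Horner–Wadsworth–Emmons olefination of a non-enolisable aldehyde; the stabilised sulfonyl phosphonate anion gives the (E)-vinyl sulfone and does not deprotonate the ester.

Step 8
Reactants: 11 vinyl sulfone ester
Product: 12 vinyl sulfone acid (C8 = CO2H)
Conditions: Me3SnOH, ClCH2CH2Cl, 80 °C; then 1 M HCl
Reagents that add atoms: trimethyltin hydroxide, C[Sn](C)(C)O
Why: Mild tin hydroxide hydrolysis is selective for the unhindered methyl ester; the lactone carbonyl is shielded by the quaternary C4, and the reagent is not basic enough to add to the vinyl sulfone.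

Step 9
Reactants: 12 vinyl sulfone acid; 13 Meldrum's acid; 14 ethanethiol
Product: 16 β-keto thioester (C8 ketone, C14 CH2, C13 = C(O)SEt), via acyl Meldrum's acid 15 (not isolated)
Conditions: DCC, DMAP, CH2Cl2, 0 °C to rt; then 14, PhMe, 80 °C, sealed tube
Reagents that add atoms: none
Why: C-acylation of Meldrum's acid by the carbodiimide-activated acid, then thermal loss of acetone and carbon dioxide to an acylketene that the thiol traps (acyl Meldrum's acid route to β-keto esters and thioesters). The second stage is free of base, which suppresses thiol addition to the vinyl sulfone.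

Step 10
Reactants: 16 β-keto thioester; 17 2,5-dimethoxybenzyl bromide
Product: 18 benzylated β-keto thioester (C14 carries the arylmethyl group; C14 epimers)
Conditions: K2CO3, acetone, rt
Reagents that add atoms: none
Why: C-alkylation of the soft β-dicarbonyl enolate with a reactive benzylic bromide; the new centre at C14 becomes sp2 in the next step.

Step 11
Reactants: 18 benzylated β-keto thioester
Product: 19 (Z)-enol triflate (C8–OTf cis to the thioester carbonyl C13)
Conditions: NaH, THF, 0 °C; then PhNTf2, 0 °C to rt
Reagents that add atoms: N-phenylbis(trifluoromethanesulfonimide), O=S(=O)(N(c1ccccc1)S(=O)(=O)C(F)(F)F)C(F)(F)F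
Why: The sodium enolate is chelated between the two carbonyl oxygens, so O-sulfonylation of the ketone oxygen gives the (Z)-enol triflate, as for α-substituted β-keto esters; this fixes the alkene geometry for the diene.

Step 12
Reactants: 19 (Z)-enol triflate
Product: 21 (E)-enone (C17 methyl cis to the acetyl carbon C13, tether cis to the arylmethyl group), via (E)-enethioate 20 (not isolated)
Conditions: Pd(PPh3)4 (10 mol %), MeZnCl (5 equiv), THF, 0 to 50 °C
Reagents that add atoms: methylzinc chloride, C[Zn]Cl
Why: Negishi coupling at the alkenyl triflate proceeds with retention and places C17 cis to C13; the same zerovalent palladium and zinc reagent then convert the thioester into the methyl ketone (Fukuyama coupling), which supplies C12. Organozinc reagents attack neither the lactone nor the vinyl sulfone.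

Step 13
Reactants: 21 (E)-enone
Product: 22 silyloxydiene (C12=C13(OTBS)–C14=C8, vinyl sulfone on C10; the cycloaddition precursor)
Conditions: KN(SiMe3)2, THF, −78 °C; then TBSCl, −78 to 0 °C
Reagents that add atoms: tert-butyldimethylsilyl chloride, CC(C)(C)[Si](C)(C)Cl
Why: Kinetic deprotonation of the enone at the α′ methyl (C12) by a hindered, non-nucleophilic amide and O-silylation give the cross-conjugated 2-silyloxydiene; γ-deprotonation and addition to the vinyl sulfone are slower at −78 °C.

Step 14
Reactants: 22 silyloxydiene
Product: 23 cycloadduct (rings A, B, C; C13 TBS enol ether C13=C14; 8β-CH3, 9α-H, 11α-SO2Ph)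
Conditions: PhMe (0.01 M), BHT, 180 °C, sealed tube
Reagents that add atoms: none
Why: On heating, the 2-silyloxydiene C8=C14–C13=C12 and the sulfonyl-activated alkene C9=C11 combine in a concerted, asynchronous, suprafacial [4+2] cycloaddition; the closest known reaction type is the thermal intramolecular Diels–Alder reaction of 1,7,9-decatrienes that carry a vinyl sulfone dienophile and a 2-silyloxydiene. Ring C closes as the six-membered cycloadduct (bonds C8–C9 and C11–C12) and ring B as the fused ring through the four-atom tether C7–C6–C5–C10, the bridged mode being out of reach for so short a tether. The tether therefore fixes the regiochemistry, although the diene coefficients would pair C12 with C9; the sulfone still lowers the LUMO and the silyloxy group raises the HOMO, which the hindered C8–C9 union needs. C8 is set by the (E)-diene (tether outside, methyl inside) together with a chair-like tether in which C6 and C9 leave ring A equatorially, so that of the two groups on C8 the smaller methyl takes the axial β position beside C20. C9 follows from the tether-exo arrangement, which gives the trans B/C fusion with H9 α; the (E)-alkene geometry then puts the endo sulfonyl group α on C11, a centre that is erased in step 15. The step needs trans over cis fusion and cycloaddition faster than [1,5]-hydrogen shift from the inside methyl; the rigid, gem-disubstituted C10 anchor and the C14 substituent, which favours the s-cis diene, are what the substrate offers for both.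

Step 15
Reactants: 23 cycloadduct
Product: 25 tricyclic 13-ketone (14β-arylmethyl, 14α-H), via desulfonylated enol ether 24 (not isolated)
Conditions: SmI2, HMPA, THF, MeOH, −20 °C to rt; then 2 M HCl, THF, rt
Reagents that add atoms: none
Why: Single-electron reductive cleavage of the C11–S bond is run while C13 is still a silyl enol ether, because a sulfonyl group β to a free C13 carbonyl would be lost as sulfinate by E1cB elimination. Acid hydrolysis then protonates C14 axially from the α face, anti to the axial C17, which puts the arylmethyl group equatorial (β); the same epimer is favoured at equilibrium.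

Step 16
Reactants: 25 tricyclic 13-ketone
Product: 26 exocyclic alkene (C13=C16H2)
Conditions: Zn, CH2Br2, TiCl4, THF/CH2Cl2, 0 °C to rt
Reagents that add atoms: dibromomethane, BrCBr
Why: Takai–Lombardo methylenation is non-basic, so C14 is not epimerised, and it is selective for ketones over lactones.

Step 17
Reactants: 26 exocyclic alkene
Product: 27 di-O-methyl ether of the target (13α-OH equatorial, 13β-CH3 axial)
Conditions: Co(acac)2 (20 mol %), PhSiH3, O2 (1 atm), THF/i-PrOH, rt
Reagents that add atoms: dioxygen, O=O
Why: Mukaiyama hydration: hydrogen-atom transfer from a cobalt hydride to the CH2 terminus gives the tertiary C13 radical, which is trapped by dioxygen from the equatorial α side because the axial β approach is blocked by the syn-axial C17. This is the same outcome as in hydrations of 8(17)-enes of the labdane series, which have the same local arrangement.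

Step 18
Reactants: 27 di-O-methyl ether of the target
Product: 29 strongylophorine-8, via quinone 28 (not isolated)
Conditions: (NH4)2Ce(NO3)6, MeCN/H2O, 0 °C; then Na2S2O4, EtOAc/H2O, rt
Reagents that add atoms: water, O
Why: Oxidative demethylation of the 1,4-dimethoxyarene removes both methyl groups and gives the quinone, and dithionite then reduces it to the free hydroquinone with two phenolic hydroxyls. No stereocentre is involved, and the short, cold oxidation and neutral reduction avoid dehydration of the tertiary alcohol or its cyclisation onto the arene.

## Compound list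

1 | (+)-podocarpic acid | C[C@]12CCC[C@](C)(C(=O)O)[C@@H]1CCc1ccc(O)cc12 | starting material
2 | methyl podocarpate (methyl 12-hydroxypodocarpa-8,11,13-trien-19-oate) | C[C@]12CCC[C@](C)(C(=O)OC)[C@@H]1CCc1ccc(O)cc12 | intermediate
3 | seco-diacid: 11,12,13,14-tetranor-8,9-secopodocarpane-8,9,19-trioic acid 19-methyl ester (4α-CH3, 4β-CO2Me, 5α-H, 10β-CH3) | OC(=O)CC[C@@H]1[C@](C)(CCC[C@]1(C)C(=O)OC)C(=O)O | intermediate
4 | C8 methyl ester C9 acid (8,19-dimethyl ester of 3) | COC(=O)CC[C@@H]1[C@](C)(CCC[C@]1(C)C(=O)OC)C(=O)O | intermediate
5 | C20 acetate (20-acetoxy derivative of 4) | COC(=O)CC[C@@H]1[C@](COC(C)=O)(CCC[C@]1(C)C(=O)OC)C(=O)O | intermediate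
6 | C20 alcohol (20-hydroxy derivative of 4) | COC(=O)CC[C@@H]1[C@](CO)(CCC[C@]1(C)C(=O)OC)C(=O)O | intermediate
7 | lactone acid (19,20-olide, C9 acid, C8 methyl ester) | COC(=O)CC[C@@H]1[C@]2(CCC[C@]1(C)C(=O)OC2)C(=O)O | intermediate
8 | lactone acid chloride (C9 = COCl) | COC(=O)CC[C@@H]1[C@]2(CCC[C@]1(C)C(=O)OC2)C(=O)Cl | intermediate
9 | lactone aldehyde (C9 = CHO) | COC(=O)CC[C@@H]1[C@]2(CCC[C@]1(C)C(=O)OC2)C=O | intermediate
10 | diethyl (phenylsulfonylmethyl)phosphonate | CCOP(=O)(CS(=O)(=O)c1ccccc1)OCC | starting material
11 | vinyl sulfone ester ((E)-2-(phenylsulfonyl)vinyl on C10, C8 methyl ester) | COC(=O)CC[C@@H]1[C@]2(CCC[C@]1(C)C(=O)OC2)/C=C/S(=O)(=O)c1ccccc1 | intermediate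
12 | vinyl sulfone acid (C8 = CO2H) | OC(=O)CC[C@@H]1[C@]2(CCC[C@]1(C)C(=O)OC2)/C=C/S(=O)(=O)c1ccccc1 | intermediate
13 | Meldrum's acid (2,2-dimethyl-1,3-dioxane-4,6-dione) | CC1(C)OC(=O)CC(=O)O1 | starting material
14 | ethanethiol | CCS | starting material
15 | acyl Meldrum's acid (5-acyl derivative of 13, acyl = C8 of 12) | CC1(C)OC(=O)C(C(=O)CC[C@@H]2[C@]3(CCC[C@]2(C)C(=O)OC3)/C=C/S(=O)(=O)c2ccccc2)C(=O)O1 | intermediate
16 | β-keto thioester (S-ethyl, C8 ketone) | CCSC(=O)CC(=O)CC[C@@H]1[C@]2(CCC[C@]1(C)C(=O)OC2)/C=C/S(=O)(=O)c1ccccc1 | intermediate
17 | 2,5-dimethoxybenzyl bromide | COc1ccc(OC)c(CBr)c1 | starting material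
18 | benzylated β-keto thioester (2,5-dimethoxybenzyl on C14, C14 epimers) | CCSC(=O)C(Cc1cc(OC)ccc1OC)C(=O)CC[C@@H]1[C@]2(CCC[C@]1(C)C(=O)OC2)/C=C/S(=O)(=O)c1ccccc1 | intermediate
19 | (Z)-enol triflate (C8–OTf cis to C13) | CCSC(=O)/C(Cc1cc(OC)ccc1OC)=C(\OS(=O)(=O)C(F)(F)F)CC[C@@H]1[C@]2(CCC[C@]1(C)C(=O)OC2)/C=C/S(=O)(=O)c1ccccc1 | intermediate
20 | (E)-enethioate (C17 methyl cis to C13) | CCSC(=O)/C(Cc1cc(OC)ccc1OC)=C(\C)CC[C@@H]1[C@]2(CCC[C@]1(C)C(=O)OC2)/C=C/S(=O)(=O)c1ccccc1 | intermediate
21 | (E)-enone (C13 acetyl, C8=C14 tetrasubstituted) | CC(=O)/C(Cc1cc(OC)ccc1OC)=C(\C)CC[C@@H]1[C@]2(CCC[C@]1(C)C(=O)OC2)/C=C/S(=O)(=O)c1ccccc1 | intermediate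
22 | silyloxydiene, ring A lactone with vinyl sulfone and 2-(TBS-oxy)diene arms | C=C(O[Si](C)(C)C(C)(C)C)/C(Cc1cc(OC)ccc1OC)=C(\C)CC[C@@H]2[C@]3(CCC[C@]2(C)C(=O)OC3)/C=C/S(=O)(=O)c1ccccc1 | intermediate
23 | cycloadduct, tricyclic C13 TBS enol ether with 11α-phenylsulfonyl | C[C@@]12CC[C@@H]3[C@]4(CCC[C@]3(C)C(=O)OC4)[C@H]1[C@H](S(=O)(=O)c1ccccc1)CC(O[Si](C)(C)C(C)(C)C)=C2Cc1cc(OC)ccc1OC | intermediate
24 | desulfonylated enol ether, tricyclic C13 TBS enol ether | C[C@@]12CC[C@@H]3[C@]4(CCC[C@]3(C)C(=O)OC4)[C@H]1CCC(O[Si](C)(C)C(C)(C)C)=C2Cc1cc(OC)ccc1OC | intermediate
25 | tricyclic 13-ketone (14β-(2,5-dimethoxybenzyl), 14α-H) | C[C@@]12CC[C@@H]3[C@]4(CCC[C@]3(C)C(=O)OC4)[C@H]1CCC(=O)[C@H]2Cc1cc(OC)ccc1OC | intermediate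
26 | exocyclic alkene (13-methylene) | C[C@@]12CC[C@@H]3[C@]4(CCC[C@]3(C)C(=O)OC4)[C@H]1CCC(=C)[C@H]2Cc1cc(OC)ccc1OC | intermediate
27 | strongylophorine-8 di-O-methyl ether | C[C@@]12CC[C@@H]3[C@]4(CCC[C@]3(C)C(=O)OC4)[C@H]1CC[C@](C)(O)[C@H]2Cc1cc(OC)ccc1OC | intermediate
28 | strongylophorine-8 quinone (2-substituted 1,4-benzoquinone) | C[C@@]12CC[C@@H]3[C@]4(CCC[C@]3(C)C(=O)OC4)[C@H]1CC[C@](C)(O)[C@H]2CC1=CC(=O)C=CC1=O | intermediate
29 | strongylophorine-8 (free hydroquinone) | C[C@@]12CC[C@@H]3[C@]4(CCC[C@]3(C)C(=O)OC4)[C@H]1CC[C@](C)(O)[C@H]2Cc1cc(O)ccc1O | target

## Step count and least certain steps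

Total step count: 18. Longest linear sequence: 18 steps (1 to 29); 10, 13, 14 and 17 are purchased. The cycloaddition precursor 22 is reached in 13 steps.

**Step 14 (key step).** The cycloaddition may be too slow. The C8–C9 bond joins a fully substituted diene terminus with an inside methyl to a neopentyl alkene carbon, against the electronic preference of the diene. [1,5]-Hydrogen shift from C17, loss of the silyl group or erosion of the trans/cis selectivity could then take over. If crowding at C8, where the arylmethyl group on C14 sits cis to the tether carbon C7, is what holds the reaction back, the arylmethyl group is left off the diene and attached after the cycloaddition. The fallback sets out from 16 and returns at 25. The enolate of 16 is triflated as in step 11 to the (Z)-enol triflate F1. The palladium/methylzinc sequence of step 12 gives, through the (E)-3-methyl enethioate F2, the trisubstituted (E)-enone F3. Kinetic silylation gives the diene F4, and heating as in step 14 should give the cycloadduct F5, which has a hydrogen on C14. SmI2/HMPA cleaves the sulfone to the silyl enol ether F6. Fluoride-mediated regiospecific alkylation of F6 with 17 (Bu4N[Ph3SiF2], THF) should enter axially from the α face and give the 14α-arylmethyl ketone F7. Equilibration with DBU moves the side chain to the equatorial β position of 25.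

**Step 4.** C–H activation may fail at the axial, 1,3-diaxially flanked C20 methyl, or the palladium intermediate may be diverted into β-lactone formation or decarboxylation. The fallback replaces the acid-directed palladium chemistry by hydroxyl-directed iridium chemistry. It sets out from 4 and returns at 9. Borane reduces the free C9 acid of 4 to the neopentyl alcohol F8. Et2SiH2 with [Ir(cod)OMe]2 gives the diethylhydridosilyl ether F9. With [Ir(cod)OMe]2, 3,4,7,8-tetramethyl-1,10-phenanthroline and norbornene this cyclises by γ-C–H silylation of the C20 methyl to the oxasilolane F10. Tamao–Fleming oxidation (H2O2, KHCO3) gives the bis(hydroxymethyl) diol F11, in which C10 is no longer stereogenic. Only the hydroxymethyl group cis to the C19 ester can lactonise (TsOH), which restores the C10 configuration in the hydroxy lactone F12. Dess–Martin oxidation gives 9.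

**Step 12.** The acyl coupling at the hindered, tetrasubstituted enethioate may lag behind the alkenyl coupling, and prolonged heating could erode the alkene geometry. The fallback separates the two events and changes the way the acyl–sulfur bond is engaged. It sets out from 19 and returns at 21. The zinc coupling is stopped at room temperature and 20 is isolated. Its thioester is then converted into the methyl ketone 21 by a base-free Liebeskind–Srogl coupling with methylboronic acid (Pd2(dba)3, tri(2-furyl)phosphine, copper thiophene-2-carboxylate Cu(O2CC4H3S), monovalent copper). This fallback makes no compound outside the list (none F0).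

**Step 15.** The silyl group may be lost under the reducing conditions before the C–S bond is cleaved; β-elimination of sulfinate and over-reduction would follow. The fallback uses the elimination on purpose. It sets out from 23 and returns at 25. Acid hydrolysis (2 M HCl, THF) gives the β-sulfonyl ketone F13. DBU eliminates benzenesulfinate to the 11-en-13-one F14, and hydrogenation (H2, Pd/C, EtOAc) of the disubstituted C11=C12 bond gives 25.

**Step 17.** Oxygen capture at the C13 radical may show poor facial selectivity, which would put part of the material through with the hydroxyl axial. The fallback sets the configuration by an ionic, sterically controlled epoxidation. It sets out from 26 and returns at 27. mCPBA (NaHCO3, CH2Cl2, 0 °C) should attack the exocyclic alkene from the open equatorial α side and give the spiro-epoxide F15 (oxygen α, CH2 β). MgI2 opens it at the primary carbon to the iodohydrin F16. Radical deiodination (Bu3SnH, AIBN, PhH, 80 °C) turns the CH2I group into the axial methyl of 27.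

## Further compounds

F1 | step 14 | (Z)-enol triflate of 16 (no substituent on C14) | CCSC(=O)/C=C(\OS(=O)(=O)C(F)(F)F)CC[C@@H]1[C@]2(CCC[C@]1(C)C(=O)OC2)/C=C/S(=O)(=O)c1ccccc1
F2 | step 14 | (E)-3-methyl enethioate (C17 cis to C13, H on C14) | CCSC(=O)/C=C(\C)CC[C@@H]1[C@]2(CCC[C@]1(C)C(=O)OC2)/C=C/S(=O)(=O)c1ccccc1
F3 | step 14 | trisubstituted (E)-enone (H on C14) | CC(=O)/C=C(\C)CC[C@@H]1[C@]2(CCC[C@]1(C)C(=O)OC2)/C=C/S(=O)(=O)c1ccccc1
F4 | step 14 | silyloxydiene lacking the arylmethyl group | C=C(O[Si](C)(C)C(C)(C)C)/C=C(\C)CC[C@@H]1[C@]2(CCC[C@]1(C)C(=O)OC2)/C=C/S(=O)(=O)c1ccccc1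
F5 | step 14 | cycloadduct lacking the arylmethyl group (C13 TBS enol ether, 11α-sulfone) | C[C@@]12CC[C@@H]3[C@]4(CCC[C@]3(C)C(=O)OC4)[C@H]1[C@H](S(=O)(=O)c1ccccc1)CC(O[Si](C)(C)C(C)(C)C)=C2
F6 | step 14 | desulfonylated C13 TBS enol ether lacking the arylmethyl group | C[C@@]12CC[C@@H]3[C@]4(CCC[C@]3(C)C(=O)OC4)[C@H]1CCC(O[Si](C)(C)C(C)(C)C)=C2
F7 | step 14 | 14-epimer of 25 (14α-arylmethyl 13-ketone) | C[C@@]12CC[C@@H]3[C@]4(CCC[C@]3(C)C(=O)OC4)[C@H]1CCC(=O)[C@@H]2Cc1cc(OC)ccc1OC
F8 | step 4 | C9 alcohol of 4 (C10 carries CH3 and CH2OH) | COC(=O)CC[C@@H]1[C@](C)(CCC[C@]1(C)C(=O)OC)CO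
F9 | step 4 | diethylhydridosilyl ether of F8 | COC(=O)CC[C@@H]1[C@](C)(CCC[C@]1(C)C(=O)OC)CO[SiH](CC)CC
F10 | step 4 | oxasilolane spiro-fused at C10 (C9–O–Si–C20) | COC(=O)CC[C@@H]1[C@]2(CCC[C@]1(C)C(=O)OC)CO[Si](CC)(CC)C2
F11 | step 4 | C10 bis(hydroxymethyl) diol | COC(=O)CC[C@@H]1C(CO)(CO)CCC[C@]1(C)C(=O)OC
F12 | step 4 | hydroxy lactone (19,20-olide, C9 = CH2OH) | COC(=O)CC[C@@H]1[C@]2(CCC[C@]1(C)C(=O)OC2)CO
F0 | step 12 | none | none
F13 | step 15 | β-sulfonyl ketone (13-ketone, 11α-sulfone) | C[C@@]12CC[C@@H]3[C@]4(CCC[C@]3(C)C(=O)OC4)[C@H]1[C@H](S(=O)(=O)c1ccccc1)CC(=O)[C@H]2Cc1cc(OC)ccc1OC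
F14 | step 15 | 11-en-13-one | C[C@@]12CC[C@@H]3[C@]4(CCC[C@]3(C)C(=O)OC4)[C@H]1C=CC(=O)[C@H]2Cc1cc(OC)ccc1OC
F15 | step 17 | 13α,16-spiro-epoxide | C[C@@]12CC[C@@H]3[C@]4(CCC[C@]3(C)C(=O)OC4)[C@H]1CC[C@]5(OC5)[C@H]2Cc1cc(OC)ccc1OC
F16 | step 17 | 16-iodo 13α-alcohol (iodohydrin) | C[C@@]12CC[C@@H]3[C@]4(CCC[C@]3(C)C(=O)OC4)[C@H]1CC[C@](CI)(O)[C@H]2Cc1cc(OC)ccc1OC
A1 | alternative 1 | tricyclic lactone 8(14)-en-13β-ol (allylic alcohol, no C8 or C14 substituent) | O[C@@H]1CC[C@H]2C(=C1)CC[C@@H]3[C@]24CCC[C@]3(C)C(=O)OC4
A2 | alternative 1 | 8β,14β-methano 13β-alcohol | O[C@@H]1CC[C@H]2[C@@]5(C[C@H]15)CC[C@@H]3[C@]24CCC[C@]3(C)C(=O)OC4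
A3 | alternative 2 | ring C C9 alkenyl triflate tethered through C7–C6 to a ring A methyl ester with exocyclic C10 methylene | C[C@@]1(CC[C@@H]2C(=C)CCC[C@]2(C)C(=O)OC)C(OS(=O)(=O)C(F)(F)F)=CC[C@](C)(O[Si](CC)(CC)CC)[C@H]1Cc1cc(OC)ccc1OC
A4 | alternative 2 | tricyclic C20 pinacol boronate with C9=C11 alkene | C[C@@]12CC[C@@H]3[C@](CB4OC(C)(C)C(C)(C)O4)(CCC[C@]3(C)C(=O)OC)C1=CC[C@](C)(O[Si](CC)(CC)CC)[C@H]2Cc1cc(OC)ccc1OC
A5 | alternative 3 | 13-O-trimethylsilyl tricyclic lactone with a propargyl group on C14 | C[C@@]12CC[C@@H]3[C@]4(CCC[C@]3(C)C(=O)OC4)[C@H]1CC[C@](C)(O[Si](C)(C)C)[C@H]2CC#C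
A6 | alternative 3 | pentacarbonyl[methoxy(vinyl)carbene]chromium | COC(C=C)=[Cr](=C=O)(=C=O)(=C=O)(=C=O)=C=O
A7 | alternative 3 | 13-O-trimethylsilyl strongylophorine-8 mono-methyl ether (4-methoxyphenol) | C[C@@]12CC[C@@H]3[C@]4(CCC[C@]3(C)C(=O)OC4)[C@H]1CC[C@](C)(O[Si](C)(C)C)[C@H]2Cc1cc(OC)ccc1O
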